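(Its constants are made up.)

You are the chemist charging this flask and want the chain length it gives, which is the monomer in chains divided by the chains begun.

free monomer 1.5 M; protic impurity 0.750 M; initiator 28 mM; stray impurity 11 mM; time 40 min

- whether the average number of monomer units in a chain (chains begun, living or dead) reaches 20 by 40 min (yes / no)
- average number of monomer units in a chain (chains begun, living or dead) at 40 min

- the average divides the monomer in chains by the number of chains begun, living and dead together
- run time (flask): 40 min

    free monomer + initiator → living end + monomer in chains (k1 = 0.0034 M⁻¹ s⁻¹)
    free monomer + living end → monomer in chains + living end, rate k2*[living end]*[free monomer] (k2 = 0.23 M⁻¹ s⁻¹)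
    initiator + stray impurity → spent initiator (k3 = 120 M⁻¹ s⁻¹)
    protic impurity + free monomer → quenched substrate (k4 = 0.0099 M⁻¹ s⁻¹)

First the stray impurity meets the initiator. Its half-life there is 0.206 s, against 136 s for initiator starting chains, so it takes its share first. That leaves a working initiator of 17.0 mM.

Free monomer then feeds three steps, each first-order in it. Call the free monomer concentration summed over time the dose. Whatever the monomer does, initiator falls as the exponential of minus its chain-starting constant times the dose, and protic impurity as the exponential of minus its quenching constant times the dose. Their logarithmic falls therefore stand in a fixed ratio, the selectivity factor 2.91, which is the quenching constant over the chain-starting constant.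

My reckoning is a trial. Suppose one part in 4 of the working initiator survives, which needs a dose of 408 M·s. That dose quenches 0.737 M of monomer and makes 12.8 mM of living ends. Summing living ends against the dose, growth and starts take up 0.744 M. Together that is 1.48 M of the 1.5 M charged, so the trial nearly closes. With living ends at this level, free monomer's half-life by propagation is 3.94 min, and 40 min holds 10.2 of them. Counting what the quenching leaves as monomer in chains, I commit to a length of 59.6, which passes 20.

The forecast says yes, with 59 in a range from 55 to 64, taking “about three-quarters” of the working initiator as starting chains.

The flask gives yes: the length reaches 20 at 2.41 min and stands at 59.4 at 40 min, with 0.0128 M of living ends.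

At 5.94 min in this flask, free monomer's half-life by quenching is 23 min, against 8.5 h by starting chains, so quenching takes it faster. Over the run the selectivity factor ties the two together: initiator left at 40.0 min is 15% of its charge, or 4.17 mM of the working 17.0 mM, and 2.91 times that logarithmic fall gives protic impurity left at 1.67% of its charge, where the flask holds 1.7%.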